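**Retrosynthetic overview**
- Target ⇐ 1-docosyl-2,3,3,5,6,6-hexamethoxycyclohexa-1,4-diene (a quinone bis-ketal) by one acid treatment: ketal hydrolysis, then selective hydrolysis of the chain-flanked C2 methoxy group.
- Bis-ketal ⇐ 14-(2,3,5,6-tetramethoxyphenyl)tetradecanoic acid + decanoic acid in one anodic operation: bis-methoxylation of the ring and mixed Kolbe coupling, which joins C9 and C10 of the chain (numbered from CH3) as two primary radicals, i.e. two carbons of like polarity.
- Enabling feature: the chain is unbranched and heteroatom-free, so C9 and C10 are plain CH2 groups that each trace back to a CO2H-bearing carbon. The ring, oxygenated at C1, C2, C4 and C5, is the hydrolysis product of the single para bis-ketal an anode makes from a 1,2,4,5-tetramethoxybenzene, and twelve CH2 groups (C11–C22) insulate it from the radical site.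
- Arene acid ⇐ malonic ester synthesis on 3-(12-bromododecyl)-1,2,4,5-tetramethoxybenzene ⇐ lithiated 1,2,4,5-tetramethoxybenzene + 1,12-dibromododecane.
- Ring order: the only ring, the six-membered carbocycle, is never built; it comes intact from 1,2,4,5-tetramethoxybenzene and only changes oxidation level (arene → bis-ketal → quinone).

Key step: step 4

Remark: the target has no stereocentre and is taken as the 2-hydroxy-1,4-quinone tautomer drawn; ring atoms are numbered as in 3-docosyl-2-hydroxy-5-methoxy-1,4-benzoquinone, chain atoms from CH3 (C1) to the ring-bound CH2 (C22).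

Step 1
Reactants: 1 1,2,4,5-tetramethoxybenzene; 2 1,12-dibromododecane
Product: 4 3-(12-bromododecyl)-1,2,4,5-tetramethoxybenzene, via 2,3,5,6-tetramethoxyphenyllithium 3 (not isolated)
Conditions: n-BuLi (1.05 equiv), TMEDA, THF, 0 °C to rt; then 2 (3 equiv), THF, −78 °C to rt
Reagents that add atoms: none
Why: Directed ortho-lithiation between two methoxy groups (the only kind of ring C–H in 1) followed by SN2 alkylation of the aryllithium with a primary bromide, the threefold excess of dibromide suppressing a second arylation.

Step 2
Reactants: 4 3-(12-bromododecyl)-1,2,4,5-tetramethoxybenzene; 5 diethyl malonate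
Product: 6 diethyl 2-[12-(2,3,5,6-tetramethoxyphenyl)dodecyl]propanedioate
Conditions: NaH, 5 (3 equiv), NaI (cat.), THF/DMF, 0 °C to 65 °C
Reagents that add atoms: none
Why: Malonic ester alkylation (SN2 of sodiomalonate on a primary bromide with iodide catalysis) adds the two carbons that turn the C12 tether into the C14 acid needed for a decarboxylative coupling, excess malonate limiting dialkylation.

Step 3
Reactants: 6 diethyl 2-[12-(2,3,5,6-tetramethoxyphenyl)dodecyl]propanedioate
Product: 8 14-(2,3,5,6-tetramethoxyphenyl)tetradecanoic acid, via 2-[12-(2,3,5,6-tetramethoxyphenyl)dodecyl]propanedioic acid 7 (not isolated)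
Conditions: KOH, EtOH/H2O, reflux; aq. HCl to pH 1; then neat under Ar, 150–160 °C
Reagents that add atoms: potassium hydroxide, [K+].[OH-]
Why: Saponification followed by thermal decarboxylation of the malonic acid (malonic ester synthesis), conditions to which the aryl methyl ethers are inert.

Step 4
Reactants: 8 14-(2,3,5,6-tetramethoxyphenyl)tetradecanoic acid; 9 decanoic acid
Product: 11 1-docosyl-2,3,3,5,6,6-hexamethoxycyclohexa-1,4-diene, via 14-(2,3,3,5,6,6-hexamethoxycyclohexa-1,4-dien-1-yl)tetradecanoic acid 10 (not isolated)
Conditions: Pt anode/Pt cathode, undivided cell, NaOMe (3 equiv, regenerated at the cathode), dry MeOH, 45 °C, ca. 10 mA cm−2, 2.5–3 F mol−1; then 9 (8 equiv), petroleum ether overlayer, ca. 0.25 A cm−2, until faintly alkaline; chromatography on Et3N-deactivated silica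
Reagents that add atoms: methanol, CO
Why: Proposed new method: one electrolysis is expected to run two anodic reactions in the order of their potentials: at low current density the tetramethoxyarene of 8 (oxidised more than 1 V below a carboxylate) loses two electrons and takes up two methoxides at the para methoxy-bearing carbons that become C1 and C4 of the quinone, giving bis-ketal acid 10, and once decanoic acid is added and the current density is raised the carboxylate-covered platinum anode enters the Kolbe regime, where both acids lose an electron and CO2 and the nonyl radical and the 13-(bis-ketal)tridecyl radical combine to form the C9–C10 bond of the chain. The closest known reaction types are the mixed Kolbe electrolysis of two unbranched fatty acids and the anodic bis-methoxylation of 1,4-dimethoxyarenes to quinone bis-ketals, both carried out at platinum in methanol containing alkoxide; their combination in one cell on one substrate is the untested element. No ring is closed and no stereocentre is formed. The step needs chemoselectivity between ring and carboxylate oxidation, which the potential gap and the staged current should secure, and it needs the ring to survive the radical stage, which is plausible because 10 no longer contains an oxidisable arene, carries only hindered enol ether double bonds to which nucleophilic primary alkyl radicals add slowly, and holds them twelve methylenes (C11–C22) away from the radical centre. Cross- over homo-coupling is secured only statistically by the eightfold excess of 9, the co-product octadecane being removed with hexane, and both radicals are unbranched primary ones that resist over-oxidation to cations (Hofer–Moest pathway). The two para pairs of methoxy-bearing carbons in 8 are related by the mirror plane through the chain-bearing carbon, so only one para bis-ketal can form.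

Step 5
Reactants: 11 1-docosyl-2,3,3,5,6,6-hexamethoxycyclohexa-1,4-diene
Product: 13 3-docosyl-2-hydroxy-5-methoxy-1,4-benzoquinone (target), via 3-docosyl-2,5-dimethoxy-1,4-benzoquinone 12 (not isolated)
Conditions: 60–70% aq. HClO4, 1,4-dioxane/CH2Cl2, rt
Reagents that add atoms: water, O
Why: Acid hydrolysis of both dimethyl ketals releases the para-quinone with its carbonyls fixed at the anodically methoxylated carbons, and perchloric acid should then hydrolyse selectively the vinylogous ester methoxy flanked by the chain (addition–elimination of water at C2, the more basic and sterically twisted vinylogous ester), the established way from 3-alkyl-2,5-dimethoxy-1,4-benzoquinones to 3-alkyl-2-hydroxy-5-methoxy-1,4-benzoquinones.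

**Compound list**
1 | 1,2,4,5-tetramethoxybenzene | COc1cc(OC)c(OC)cc1OC | starting material
2 | 1,12-dibromododecane | BrCCCCCCCCCCCCBr | starting material
3 | 2,3,5,6-tetramethoxyphenyllithium | COc1cc(OC)c(OC)c([Li])c1OC | intermediate
4 | 3-(12-bromododecyl)-1,2,4,5-tetramethoxybenzene | COc1cc(OC)c(OC)c(CCCCCCCCCCCCBr)c1OC | intermediate
5 | diethyl malonate | CCOC(=O)CC(=O)OCC | starting material
6 | diethyl 2-[12-(2,3,5,6-tetramethoxyphenyl)dodecyl]propanedioate | CCOC(=O)C(CCCCCCCCCCCCc1c(OC)c(OC)cc(OC)c1OC)C(=O)OCC | intermediate
7 | 2-[12-(2,3,5,6-tetramethoxyphenyl)dodecyl]propanedioic acid | OC(=O)C(CCCCCCCCCCCCc1c(OC)c(OC)cc(OC)c1OC)C(=O)O | intermediate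
8 | 14-(2,3,5,6-tetramethoxyphenyl)tetradecanoic acid | OC(=O)CCCCCCCCCCCCCc1c(OC)c(OC)cc(OC)c1OC | intermediate
9 | decanoic acid | CCCCCCCCCC(=O)O | starting material
10 | 14-(2,3,3,5,6,6-hexamethoxycyclohexa-1,4-dien-1-yl)tetradecanoic acid | OC(=O)CCCCCCCCCCCCCC1=C(OC)C(OC)(OC)C=C(OC)C1(OC)OC | intermediate
11 | 1-docosyl-2,3,3,5,6,6-hexamethoxycyclohexa-1,4-diene | CCCCCCCCCCCCCCCCCCCCCCC1=C(OC)C(OC)(OC)C=C(OC)C1(OC)OC | intermediate
12 | 3-docosyl-2,5-dimethoxy-1,4-benzoquinone | CCCCCCCCCCCCCCCCCCCCCCC1=C(OC)C(=O)C=C(OC)C1=O | intermediate
13 | 3-docosyl-2-hydroxy-5-methoxy-1,4-benzoquinone | CCCCCCCCCCCCCCCCCCCCCCC1=C(O)C(=O)C=C(OC)C1=O | target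

**Totals**
Total step count: 5. Longest linear sequence: 5 steps (1 → 4 → 6 → 8 → 11 → 13).

**Steps most likely to fail**

Step 4 (proposed new method). Possible failures: radical generation before ring oxidation is complete, so that alkyl radicals attack the arene radical cation; over-oxidation of the enol ether double bonds at the Kolbe potential; hydrolysis of the bis-ketal by adventitious water followed by cathodic reduction; passivation of the anode by waxy products; and loss of material to homo-coupling. The fallback uses known chemistry, sets out from 8 (with 9) and comes back to the route at 12. Acid 8 is esterified with N-hydroxyphthalimide (DIC, DMAP cat., CH2Cl2) to the redox-active ester 1,3-dioxoisoindolin-2-yl 14-(2,3,5,6-tetramethoxyphenyl)tetradecanoate F1, and 9 likewise to 1,3-dioxoisoindolin-2-yl decanoate F2. Nickel-electrocatalytic doubly decarboxylative C(sp3)–C(sp3) coupling of F1 with F2 (3 equiv) (NiCl2·glyme/terpyridine cat., AgNO3, Mg anode, RVC cathode, DMF, rt) is a reductive radical coupling that leaves the electron-rich arene untouched and should give 3-docosyl-1,2,4,5-tetramethoxybenzene F3 with the same C9–C10 bond. Oxidative demethylation of F3 with ceric ammonium nitrate (MeCN/H2O, 0 °C) should give 12, separable from any ortho-quinone isomer, which is then treated with HClO4 as in step 5.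

Step 5. Possible failure: loss of regiocontrol in the vinylogous ester hydrolysis, with water attacking at C5 or at both methoxy-bearing carbons, so that the isomeric hydroxy-methoxyquinone or the dihydroxyquinone forms. The fallback sets out from 11 and comes back at 13. Compound 11 is hydrolysed with dilute HCl in THF and 12 is isolated. Both vinylogous esters are then saponified (aq. NaOH, EtOH, then HCl) to 3-docosyl-2,5-dihydroxy-1,4-benzoquinone F4. Fischer-type etherification of F4 (MeOH, cat. H2SO4, reflux, stopped at the mono-ether) should take the unhindered hydroxyl remote from the chain (C5) and give 13.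

Step 1. Possible failures: a second arylation of the dibromide, bromine–lithium exchange and E2 elimination at the hindered aryllithium, with low conversion. The fallback replaces the SN2 alkylation by acylation and deoxygenation; it sets out from 1 and comes back at 4. Commercial 12-bromododecanoic acid is converted with oxalyl chloride (cat. DMF, CH2Cl2) into 12-bromododecanoyl chloride F5. Aryllithium 3 (from 1 as in step 1) is added to F5 at −78 °C (inverse addition) to give 12-bromo-1-(2,3,5,6-tetramethoxyphenyl)dodecan-1-one F6. Ionic hydrogenation of this electron-rich aryl ketone (Et3SiH, TFA, CH2Cl2, 0 °C to rt) should give 4.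

**Further compounds**
F1 | step 4 | 1,3-dioxoisoindolin-2-yl 14-(2,3,5,6-tetramethoxyphenyl)tetradecanoate | O=C(CCCCCCCCCCCCCc1c(OC)c(OC)cc(OC)c1OC)ON1C(=O)c2ccccc2C1=O
F2 | step 4 | 1,3-dioxoisoindolin-2-yl decanoate | CCCCCCCCCC(=O)ON1C(=O)c2ccccc2C1=O
F3 | step 4 | 3-docosyl-1,2,4,5-tetramethoxybenzene | CCCCCCCCCCCCCCCCCCCCCCc1c(OC)c(OC)cc(OC)c1OC
F4 | step 5 | 3-docosyl-2,5-dihydroxy-1,4-benzoquinone | CCCCCCCCCCCCCCCCCCCCCCC1=C(O)C(=O)C=C(O)C1=O
F5 | step 1 | 12-bromododecanoyl chloride | O=C(Cl)CCCCCCCCCCCBr
F6 | step 1 | 12-bromo-1-(2,3,5,6-tetramethoxyphenyl)dodecan-1-one | COc1cc(OC)c(OC)c(C(=O)CCCCCCCCCCCBr)c1OC
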